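Ring B (C5–C6–C7–C8–C9–C10, labdane numbering) is closed last, at the hindered C9–C10 bond, by a cation–olefin cyclisation of a monocyclic ring-A precursor. The step exploits the anti array Me-20/C10–C9(H)–C8–O and the 1,5-relationship of O-8 to C13. A C10 cation adds to the (E)-C8=C9 alkene while the C13 ketone oxygen captures C8, which sets C10, C9 and C8 at once and leaves the hydroxy ketone that becomes the diene. The precursor, a cyclohexene carrying C4/C5 and the keto-alkenyl chain, comes from an enantioselective Diels–Alder reaction of methacrolein with a triene made from geranylacetone; the cinnamate is already in place.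

Key step: step 7

Remark: positions are given in labdane numbering (C1–C20), and commercial geranylacetone is taken as its pure (5E) isomer.

Step 1
Reactants: 1 (E)-geranylacetone
Product: 2 (5E,9E)-11-hydroxy-6,10-dimethylundeca-5,9-dien-2-one
Conditions: SeO2 (0.3 equiv), t-BuOOH (3 equiv), salicylic acid (0.1 equiv), CH2Cl2, 0 °C → rt
Reagents that add atoms: tert-butyl hydroperoxide, CC(C)(C)OO
Why: SeO2-catalysed allylic oxidation (ene reaction followed by [2,3]-sigmatropic shift) attacks the electron-rich terminal trisubstituted alkene at its (E)-methyl group, so the CH2OH ends up trans to the chain and the ketone is left alone at room temperature.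

Step 2
Reactants: 2 (5E,9E)-11-hydroxy-6,10-dimethylundeca-5,9-dien-2-one
Product: 3 (2E,6E)-2,6-dimethyl-10-oxoundeca-2,6-dienal
Conditions: activated MnO2 (15 equiv), CH2Cl2, rt
Reagents that add atoms: none
Why: MnO2 oxidation of an allylic alcohol stops at the enal and does not touch the alkene geometry or the ketone.

Step 3
Reactants: 3 (2E,6E)-2,6-dimethyl-10-oxoundeca-2,6-dienal
Product: 4 (5E,9E)-6,10-dimethyldodeca-5,9,11-trien-2-one
Conditions: Ph3PCH3Br (1.1 equiv), KHMDS (1.05 equiv), THF, 0 °C; then 3, −78 → −20 °C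
Reagents that add atoms: methyltriphenylphosphonium bromide (as its ylide), C[P+](c1ccccc1)(c1ccccc1)c1ccccc1.[Br-]
Why: Wittig methylenation with about one equivalent of ylide at low temperature should take the aldehyde much faster than the methyl ketone and gives the (E)-diene whose chain-bearing terminus points outward.

Step 4
Reactants: 4 (5E,9E)-6,10-dimethyldodeca-5,9,11-trien-2-one; 5 methacrolein
Product: 6 (1S,2R)-1,3-dimethyl-2-[(3E)-3-methyl-7-oxooct-3-en-1-yl]cyclohex-3-ene-1-carbaldehyde
Conditions: N-protonated B-(o-tolyl)oxazaborolidine from α,α-diphenylprolinol, triflimide salt (20 mol %), CH2Cl2, −78 → −40 °C; dienophile in excess, removed on evaporation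
Reagents that add atoms: none
Why: In this enantioselective Lewis-acid-catalysed Diels–Alder reaction the alkyl-bearing diene terminus should dictate the "ortho" regiochemistry (as with 1-vinylcyclohexene), the endo-formyl transition state of the (E)-diene places the chain cis to CHO, and the catalyst antipode that leaves the Cα-Re face of bound methacrolein open sets C4 (S) and C5 (R) together.

Step 5
Reactants: 6 (1S,2R)-1,3-dimethyl-2-[(3E)-3-methyl-7-oxooct-3-en-1-yl]cyclohex-3-ene-1-carbaldehyde
Product: 7 (5E)-8-[(1R,6S)-6-(hydroxymethyl)-2,6-dimethylcyclohex-2-en-1-yl]-6-methyloct-5-en-2-one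
Conditions: NaBH4 (0.35 equiv), EtOH/CH2Cl2 (3:7), −78 °C
Reagents that add atoms: none
Why: Chemoselective borohydride reduction at −78 °C should take the aldehyde and leave the methyl ketone, and no stereocentre is touched.

Step 6
Reactants: 7 (5E)-8-[(1R,6S)-6-(hydroxymethyl)-2,6-dimethylcyclohex-2-en-1-yl]-6-methyloct-5-en-2-one; 8 (2E)-3-(4-methoxyphenyl)prop-2-enoyl chloride
Product: 9 [(1S,2R)-1,3-dimethyl-2-[(3E)-3-methyl-7-oxooct-3-en-1-yl]cyclohex-3-en-1-yl]methyl (2E)-3-(4-methoxyphenyl)prop-2-enoate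
Conditions: Et3N (2 equiv), DMAP (0.1 equiv), CH2Cl2, 0 °C → rt
Reagents that add atoms: none
Why: DMAP-catalysed acylation of the primary neopentyl alcohol installs the final ester, which has no acidic α-hydrogen and whose acylated oxygen cannot later attack the C10 cation.

Step 7
Reactants: 9 [(1S,2R)-1,3-dimethyl-2-[(3E)-3-methyl-7-oxooct-3-en-1-yl]cyclohex-3-en-1-yl]methyl (2E)-3-(4-methoxyphenyl)prop-2-enoate
Product: 11 (4S,5R,8R,9R,10S)-8-hydroxy-13-oxo-14,15-dinorlabdan-19-yl (2E)-3-(4-methoxyphenyl)prop-2-enoate, via tricyclic enol ether 10 (not isolated)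
Conditions: TfOH (4 equiv), 2-nitropropane, 0.01 M, −78 °C; Et3N quench; then AcOH/THF/H2O (3:1:1), rt
Reagents that add atoms: water, O
Why: Markovnikov protonation of the ring alkene at C1 gives the tertiary C10 cation, C9 of the (E)-C8=C9 alkene attacks it, and the C13 carbonyl oxygen captures the developing C8 cation anti to the new bond; the amine quench gives enol ether 10 and mild aqueous acid opens it to hydroxy ketone 11. The closest known reaction type is the superacid-mediated cation–olefin cyclisation of monocyclic homofarnesyl acids, alcohols and ketones with internal oxygen termination, which gives sclareolide-, ambroxide- and sclareol-oxide-type products. Ring B closes in a 6-endo-trig cation–olefin mode through a chair transition state, and the temporary oxacycle closes by six-membered capture of the C8 cation by the carbonyl oxygen and is reopened by the hydrolysis, so no further ring is formed afterwards. C10 is controlled by the C5 stereocentre: its equatorial tether delivers C9 to the α face, anti to the axial C4–CH2O group, so Me-20 becomes axial (β) and the ring fusion trans. C9 and C8 follow from anti addition across the E alkene in the chair, which places C11 equatorial (β), O-8 equatorial (α) and Me-17 axial (β). The step needs initiation at C10 without a 1,2-hydride shift from C5, without scrambling of the alkene geometry and without bridging from C19; this should be secured by the low temperature and non-nucleophilic medium, the fast chair closure, the reversibility of premature oxygen capture at C8 in strong acid, and the acylated C19 oxygen, whose protonated cinnamate should be inert at −78 °C.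

Step 8
Reactants: 11 (4S,5R,8R,9R,10S)-8-hydroxy-13-oxo-14,15-dinorlabdan-19-yl (2E)-3-(4-methoxyphenyl)prop-2-enoate
Product: 12 (4S,5R,8R,9R,10S)-8-hydroxy-13-[(trifluoromethylsulfonyl)oxy]-14,15-dinorlabd-13(16)-en-19-yl (2E)-3-(4-methoxyphenyl)prop-2-enoate
Conditions: 11 added to KHMDS (2.2 equiv), THF, −78 °C; PhNTf2 (1.05 equiv), −78 → −20 °C; aq NH4Cl
Reagents that add atoms: N-phenyl-bis(trifluoromethanesulfonimide), O=S(=O)(N(c1ccccc1)S(=O)(=O)C(F)(F)F)C(F)(F)F
Why: After deprotonation of the tertiary alcohol, kinetic enolisation of the methyl ketone at its methyl group and O-triflation of the enolate should give the terminal enol triflate, while the hindered tertiary alkoxide and the non-enolisable cinnamate stay unchanged.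

Step 9
Reactants: 12 (4S,5R,8R,9R,10S)-8-hydroxy-13-[(trifluoromethylsulfonyl)oxy]-14,15-dinorlabd-13(16)-en-19-yl (2E)-3-(4-methoxyphenyl)prop-2-enoate
Product: 13 (4S,5R,8R,9R,10S)-8-hydroxylabda-13(16),14-dien-19-yl (2E)-3-(4-methoxyphenyl)prop-2-enoate (target)
Conditions: tributyl(vinyl)stannane (1.5 equiv), Pd(PPh3)4 (5 mol %), LiCl (3 equiv), THF, 60 °C
Reagents that add atoms: tributyl(vinyl)stannane, C=C[Sn](CCCC)(CCCC)CCCC
Why: Stille coupling of the alkenyl triflate with the vinylstannane under neutral conditions should give the 2-substituted buta-1,3-diene without affecting the ester, the tertiary alcohol or any stereocentre.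

Compound list
1 | (5E)-6,10-dimethylundeca-5,9-dien-2-one ((E)-geranylacetone) | CC(C)=CCC/C(C)=C/CCC(C)=O | starting material
2 | (5E,9E)-11-hydroxy-6,10-dimethylundeca-5,9-dien-2-one | OC/C(C)=C/CC/C(C)=C/CCC(C)=O | intermediate
3 | (2E,6E)-2,6-dimethyl-10-oxoundeca-2,6-dienal | O=C/C(C)=C/CC/C(C)=C/CCC(C)=O | intermediate
4 | (5E,9E)-6,10-dimethyldodeca-5,9,11-trien-2-one | C=C/C(C)=C/CC/C(C)=C/CCC(C)=O | intermediate
5 | methacrolein (2-methylprop-2-enal) | CC(=C)C=O | starting material
6 | (1S,2R)-1,3-dimethyl-2-[(3E)-3-methyl-7-oxooct-3-en-1-yl]cyclohex-3-ene-1-carbaldehyde | CC1=CCC[C@](C)(C=O)[C@@H]1CC/C(C)=C/CCC(C)=O | intermediate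
7 | (5E)-8-[(1R,6S)-6-(hydroxymethyl)-2,6-dimethylcyclohex-2-en-1-yl]-6-methyloct-5-en-2-one | CC1=CCC[C@](C)(CO)[C@@H]1CC/C(C)=C/CCC(C)=O | intermediate
8 | (2E)-3-(4-methoxyphenyl)prop-2-enoyl chloride | COc1ccc(/C=C/C(=O)Cl)cc1 | starting material
9 | [(1S,2R)-1,3-dimethyl-2-[(3E)-3-methyl-7-oxooct-3-en-1-yl]cyclohex-3-en-1-yl]methyl (2E)-3-(4-methoxyphenyl)prop-2-enoate | CC1=CCC[C@](C)(COC(=O)/C=C/c2ccc(OC)cc2)[C@@H]1CC/C(C)=C/CCC(C)=O | intermediate
10 | (4S,5R,8R,9R,10S)-8,13-epoxy-14,15-dinorlabd-12-en-19-yl (2E)-3-(4-methoxyphenyl)prop-2-enoate (tricyclic enol ether) | CC1=CC[C@@H]2[C@@]3(C)CCC[C@](C)(COC(=O)/C=C/c4ccc(OC)cc4)[C@@H]3CC[C@@]2(C)O1 | intermediate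
11 | (4S,5R,8R,9R,10S)-8-hydroxy-13-oxo-14,15-dinorlabdan-19-yl (2E)-3-(4-methoxyphenyl)prop-2-enoate | CC(=O)CC[C@@H]1[C@@]2(C)CCC[C@](C)(COC(=O)/C=C/c3ccc(OC)cc3)[C@@H]2CC[C@@]1(C)O | intermediate
12 | (4S,5R,8R,9R,10S)-8-hydroxy-13-[(trifluoromethylsulfonyl)oxy]-14,15-dinorlabd-13(16)-en-19-yl (2E)-3-(4-methoxyphenyl)prop-2-enoate | C=C(OS(=O)(=O)C(F)(F)F)CC[C@@H]1[C@@]2(C)CCC[C@](C)(COC(=O)/C=C/c3ccc(OC)cc3)[C@@H]2CC[C@@]1(C)O | intermediate
13 | (4S,5R,8R,9R,10S)-8-hydroxylabda-13(16),14-dien-19-yl (2E)-3-(4-methoxyphenyl)prop-2-enoate | C=CC(=C)CC[C@@H]1[C@@]2(C)CCC[C@](C)(COC(=O)/C=C/c3ccc(OC)cc3)[C@@H]2CC[C@@]1(C)O | target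

Total step count: 9. Longest linear sequence: 9 steps (1 → 13).

Steps most likely to fail

Step 7. The cascade may start at the side-chain alkene and lose its geometry, a 1,2-hydride shift from C5 to C10 may erode the C4/C5 relationship, or the strong acid may attack the electron-rich cinnamate. The fallback separates ring closure from the cinnamate. It sets out from 7: acetylation (Ac2O, pyridine, DMAP) gives the C19 acetate F1. F1 is cyclised with chlorosulfonic acid in 2-nitropropane at −78 °C to the tricyclic enol ether acetate F2, which is hydrolysed as in step 7 to the hydroxy ketone acetate F3. Methanolysis (K2CO3, MeOH) gives the dihydroxy ketone F4. Selective acylation of its primary alcohol with 8 (Et3N, DMAP) comes back to the route at 11.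

Step 4. Facial control by the catalyst may be insufficient, or the ketone of the diene may bind and slow the Lewis acid. The fallback replaces catalyst control by resolution. It sets out from 4 and 5: a Me2AlCl-promoted cycloaddition gives the racemic cis aldehyde F5. Reduction as in step 5 gives the racemic alcohol F6. Esterification with (S)-O-methylmandelic acid (DCC, DMAP) gives the diastereomeric esters F7 and F8, which are separated by chromatography. Methanolysis of F7 (K2CO3, MeOH) comes back to the route at 7.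

Step 8. The tertiary alkoxide may add to the ketone (hemiketal formation) faster than enolisation occurs, or it may itself be triflated and eliminate. The fallback masks the alcohol instead of using the dianion. It sets out from 11: N-(trimethylsilyl)imidazole gives the silyl ether F9. KHMDS (1.1 equiv) and PhNTf2 give the silylated enol triflate F10. Dilute aqueous acid (AcOH/THF/H2O, rt) removes the silyl group and comes back to the route at 12.

Further compounds
F1 | step 7 | [(1S,2R)-1,3-dimethyl-2-[(3E)-3-methyl-7-oxooct-3-en-1-yl]cyclohex-3-en-1-yl]methyl acetate | CC1=CCC[C@](C)(COC(C)=O)[C@@H]1CC/C(C)=C/CCC(C)=O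
F2 | step 7 | (4S,5R,8R,9R,10S)-8,13-epoxy-14,15-dinorlabd-12-en-19-yl acetate (tricyclic enol ether acetate) | CC1=CC[C@@H]2[C@@]3(C)CCC[C@](C)(COC(C)=O)[C@@H]3CC[C@@]2(C)O1
F3 | step 7 | (4S,5R,8R,9R,10S)-8-hydroxy-13-oxo-14,15-dinorlabdan-19-yl acetate | CC(=O)CC[C@@H]1[C@@]2(C)CCC[C@](C)(COC(C)=O)[C@@H]2CC[C@@]1(C)O
F4 | step 7 | (4S,5R,8R,9R,10S)-8,19-dihydroxy-14,15-dinorlabdan-13-one | CC(=O)CC[C@@H]1[C@@]2(C)CCC[C@](C)(CO)[C@@H]2CC[C@@]1(C)O
F5 | step 4 | racemic cis-1,3-dimethyl-2-[(3E)-3-methyl-7-oxooct-3-en-1-yl]cyclohex-3-ene-1-carbaldehyde (racemate of 6, written without ring stereodescriptors) | CC1=CCCC(C)(C=O)C1CC/C(C)=C/CCC(C)=O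
F6 | step 4 | racemic cis-(5E)-8-[6-(hydroxymethyl)-2,6-dimethylcyclohex-2-en-1-yl]-6-methyloct-5-en-2-one (racemate of 7, written without ring stereodescriptors) | CC1=CCCC(C)(CO)C1CC/C(C)=C/CCC(C)=O
F7 | step 4 | [(1S,2R)-1,3-dimethyl-2-[(3E)-3-methyl-7-oxooct-3-en-1-yl]cyclohex-3-en-1-yl]methyl (2S)-2-methoxy-2-phenylacetate | CC1=CCC[C@](C)(COC(=O)[C@@H](OC)c2ccccc2)[C@@H]1CC/C(C)=C/CCC(C)=O
F8 | step 4 | [(1R,2S)-1,3-dimethyl-2-[(3E)-3-methyl-7-oxooct-3-en-1-yl]cyclohex-3-en-1-yl]methyl (2S)-2-methoxy-2-phenylacetate | CC1=CCC[C@@](C)(COC(=O)[C@@H](OC)c2ccccc2)[C@H]1CC/C(C)=C/CCC(C)=O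
F9 | step 8 | (4S,5R,8R,9R,10S)-13-oxo-8-(trimethylsilyloxy)-14,15-dinorlabdan-19-yl (2E)-3-(4-methoxyphenyl)prop-2-enoate | CC(=O)CC[C@@H]1[C@@]2(C)CCC[C@](C)(COC(=O)/C=C/c3ccc(OC)cc3)[C@@H]2CC[C@@]1(C)O[Si](C)(C)C
F10 | step 8 | (4S,5R,8R,9R,10S)-13-[(trifluoromethylsulfonyl)oxy]-8-(trimethylsilyloxy)-14,15-dinorlabd-13(16)-en-19-yl (2E)-3-(4-methoxyphenyl)prop-2-enoate | C=C(OS(=O)(=O)C(F)(F)F)CC[C@@H]1[C@@]2(C)CCC[C@](C)(COC(=O)/C=C/c3ccc(OC)cc3)[C@@H]2CC[C@@]1(C)O[Si](C)(C)C
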